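Everything hinges on cutting the trisubstituted C11=C12 double bond (numbering: C5 is the CH2 on the furan, C19 the lactone C=O). In the target the C12 methyl and the acetoxy carbon C10 lie on the same side of that bond. Tying the C10 oxygen to a boron atom placed on C12 and closing the five-membered oxaborole ring (B, O, C10, C11, C12) by olefin metathesis joins the two halves and locks this geometry at once. The metathesis substrate is the mixed boronic ester of a C5–C11 furyl dienol (10S) with a C12–C19 acetoxy lactone (15R,16S) ending in a 1-borylvinyl group; boron is then exchanged for methyl.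

Key step: step 16

Remark: the target is taken as the 10S,15R,16S isomer with E alkenes at C7=C8 and C11=C12, as its SMILES encodes. Because lactonisation inverts C16, the epoxide required is (15R,16R).

**Alcohol half (C5–C11)**

Step 1
Reactants: 1 (S)-epichlorohydrin; 2 ethynyltrimethylsilane
Product: 3 (2S)-1-chloro-5-(trimethylsilyl)pent-4-yn-2-ol
Conditions: 2, n-BuLi, THF, −78 °C; BF3·OEt2; then 1, −78 °C
Reagents that add atoms: none
Why: BF3-promoted opening of the oxirane by the lithium acetylide (Yamaguchi–Hirao alkynylation) occurs at the unsubstituted ring carbon, so the C–O stereocentre of 1 is carried over unchanged as the future C10.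

Step 2
Reactants: 3 (2S)-1-chloro-5-(trimethylsilyl)pent-4-yn-2-ol
Product: 5 (3S)-6-(trimethylsilyl)hex-1-en-5-yn-3-ol, via epoxide 4 (not isolated)
Conditions: Me3S+ I− (4 equiv), n-BuLi (3.9 equiv), THF, −20 °C to rt
Reagents that add atoms: trimethylsulfonium iodide, C[S+](C)C.[I-]
Why: Excess dimethylsulfonium methylide should first close the chlorohydrin to the terminal epoxide and then open it at CH2 and eliminate dimethyl sulfide (sulfonium-ylide homologation of an epoxide to an allylic alcohol), leaving the C–O stereocentre untouched.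

Step 3
Reactants: 5 (3S)-6-(trimethylsilyl)hex-1-en-5-yn-3-ol
Product: 6 (3S)-hex-1-en-5-yn-3-ol
Conditions: K2CO3 (cat.), MeOH, rt
Reagents that add atoms: none
Why: Base-catalysed methanolysis of the C(sp)–Si bond (protodesilylation) should free the terminal alkyne; the volatile product is best carried on as a concentrated CH2Cl2 solution.

Step 4
Reactants: 6 (3S)-hex-1-en-5-yn-3-ol
Product: 8 (3S,5E)-6-iodo-5-methylhexa-1,5-dien-3-ol, via alkenylalane 7 (not isolated)
Conditions: AlMe3 (3.5 equiv), Cp2ZrCl2 (0.3 equiv), CH2Cl2, 0 °C to rt; then I2, THF, −30 to 0 °C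
Reagents that add atoms: trimethylaluminium, C[Al](C)C; iodine, II
Why: Zirconium-catalysed syn carboalumination of the terminal alkyne (Negishi carboalumination) puts methyl on the internal carbon and aluminium on the terminus, and iodinolysis with retention should give the E alkenyl iodide; the hydroxyl is masked in the flask as its aluminium alkoxide and the monosubstituted alkene reacts far more slowly.

Step 5
Reactants: 9 furan-3-carbaldehyde
Product: 10 3-ethenylfuran
Conditions: Ph3PCH3Br, KOt-Bu, Et2O, 0 °C to rt
Reagents that add atoms: methyltriphenylphosphonium bromide, C[P+](c1ccccc1)(c1ccccc1)c1ccccc1.[Br-]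
Why: Wittig methylenation of the aldehyde with the non-stabilised ylide should give the vinylfuran, which is volatile and is kept as a titrated solution after filtration through silica.

Step 6
Reactants: 10 3-ethenylfuran; 8 (3S,5E)-6-iodo-5-methylhexa-1,5-dien-3-ol
Product: 12 (3S,5E)-8-(furan-3-yl)-5-methylocta-1,5-dien-3-ol, via alkylborane 11 (not isolated)
Conditions: 10 (1.5 equiv), 9-BBN (1.4 equiv), THF, 0 °C to rt; then 8, PdCl2(dppf) (5 mol %), AsPh3, Cs2CO3, DMF–THF–H2O, rt
Reagents that add atoms: none
Why: Anti-Markovnikov hydroboration of the vinyl group followed by B-alkyl Suzuki–Miyaura coupling with the alkenyl iodide should proceed with retention of the E geometry and tolerate the free hydroxyl; the iodide is added only after all B–H is consumed, which protects its own vinyl group.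

**Boronic acid half (C12–C19)**

Step 7
Reactants: 13 tert-butyl acetate; 14 2,3-dibromoprop-1-ene
Product: 15 tert-butyl 4-bromopent-4-enoate
Conditions: LiN(i-Pr)2, THF, −78 °C; then 14, −78 °C to rt
Reagents that add atoms: none
Why: SN2 alkylation of the lithium ester enolate at the allylic bromide should be clean because the vinylic bromide is inert and the tert-butyl ester resists self-condensation.

Step 8
Reactants: 15 tert-butyl 4-bromopent-4-enoate
Product: 16 4-bromopent-4-enal
Conditions: i-Bu2AlH (1.1 equiv), CH2Cl2, −78 °C; aq. potassium sodium tartrate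
Reagents that add atoms: none
Why: Partial hydride reduction of the ester at −78 °C should stop at the tetrahedral aluminate, which releases the aldehyde only on work-up.

Step 9
Reactants: 16 4-bromopent-4-enal; 17 isopropenylmagnesium bromide
Product: 18 6-bromo-2-methylhepta-1,6-dien-3-ol (racemic)
Conditions: THF, −78 to 0 °C; aq. NH4Cl
Reagents that add atoms: none
Why: Grignard 1,2-addition to the aldehyde should leave the alkenyl bromide untouched at low temperature, and the racemic carbinol centre is erased in the next step.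

Step 10
Reactants: 18 6-bromo-2-methylhepta-1,6-dien-3-ol; 19 triethyl orthoacetate
Product: 21 ethyl (4E)-8-bromo-4-methylnona-4,8-dienoate, via ketene acetal 20 (not isolated)
Conditions: 19 (6 equiv), EtCO2H (cat.), 140 °C, EtOH distilled off
Reagents that add atoms: none
Why: The Johnson–Claisen orthoester rearrangement passes through a chair transition state with the carbinol substituent equatorial and should therefore deliver the E trisubstituted C15=C16 alkene.

Step 11
Reactants: 21 ethyl (4E)-8-bromo-4-methylnona-4,8-dienoate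
Product: 22 ethyl 3-[(2R,3R)-3-(3-bromobut-3-en-1-yl)-2-methyloxiran-2-yl]propanoate
Conditions: D-fructose-derived Shi ketone (0.3 equiv), KHSO5 (Oxone), K2CO3, Bu4NHSO4, MeCN–CH2(OMe)2/aq. Na2B4O7 buffer, 0 °C
Reagents that add atoms: potassium peroxymonosulfate, [K+].[O-]S(=O)(=O)OO
Why: In the Shi asymmetric epoxidation the chiral dioxirane attacks the electron-rich E trisubstituted alkene through the spiro transition state to give the (R,R)-epoxide (C15 final, C16 provisional), while the electron-poor 2-bromoalkene should not react.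

Step 12
Reactants: 22 ethyl 3-[(2R,3R)-3-(3-bromobut-3-en-1-yl)-2-methyloxiran-2-yl]propanoate
Product: 23 (5S)-5-[(1R)-4-bromo-1-hydroxypent-4-en-1-yl]-5-methyloxolan-2-one
Conditions: CSA (10 mol %), wet CH2Cl2, rt
Reagents that add atoms: water, O
Why: In this acid-catalysed epoxy-ester lactonisation the ester carbonyl oxygen opens the protonated epoxide 5-exo at the tertiary carbon with inversion (C16 R to S) while C15 keeps its configuration, and hydrolysis of the dialkoxycarbenium ion gives the γ-lactone.

Step 13
Reactants: 23 (5S)-5-[(1R)-4-bromo-1-hydroxypent-4-en-1-yl]-5-methyloxolan-2-one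
Product: 24 (1R)-4-bromo-1-[(2S)-2-methyl-5-oxooxolan-2-yl]pent-4-en-1-yl acetate
Conditions: Ac2O, pyridine, DMAP (cat.), CH2Cl2, rt
Reagents that add atoms: acetic anhydride, CC(=O)OC(C)=O
Why: DMAP-catalysed acylation should esterify the hindered secondary alcohol, so that later no hydroxyl of this half can compete for boron.

Step 14
Reactants: 24 (1R)-4-bromo-1-[(2S)-2-methyl-5-oxooxolan-2-yl]pent-4-en-1-yl acetate
Product: 25 (1R)-1-[(2S)-2-methyl-5-oxooxolan-2-yl]-4-(4,4,5,5-tetramethyl-1,3,2-dioxaborolan-2-yl)pent-4-en-1-yl acetate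
Conditions: B2pin2, PdCl2(PPh3)2 (3 mol %), PPh3 (6 mol %), KOPh, toluene, 50 °C
Reagents that add atoms: bis(pinacolato)diboron, CC1(C)OB(OC1(C)C)B1OC(C)(C)C(C)(C)O1
Why: Miyaura borylation of the alkenyl bromide places boron on C12 with no regiochemical question, and the weak base KOPh should spare acetate and lactone and hold back Suzuki homocoupling.

Step 15
Reactants: 25 (1R)-1-[(2S)-2-methyl-5-oxooxolan-2-yl]-4-(4,4,5,5-tetramethyl-1,3,2-dioxaborolan-2-yl)pent-4-en-1-yl acetate
Product: 26 [(5R)-5-acetoxy-5-[(2S)-2-methyl-5-oxooxolan-2-yl]pent-1-en-2-yl]boronic acid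
Conditions: NaIO4, NH4OAc, acetone–H2O, rt
Reagents that add atoms: water, O
Why: Periodate cleaves the pinacol released in the hydrolysis equilibrium and so should drive the deprotection to the free boronic acid under near-neutral conditions that ester, lactone and alkene tolerate; 26 is used at once.

**Union and completion**

Step 16
Reactants: 12 (3S,5E)-8-(furan-3-yl)-5-methylocta-1,5-dien-3-ol; 26 [(5R)-5-acetoxy-5-[(2S)-2-methyl-5-oxooxolan-2-yl]pent-1-en-2-yl]boronic acid
Product: 28 (1R)-3-[(5S)-5-[(2E)-5-(furan-3-yl)-2-methylpent-2-en-1-yl]-2-hydroxy-2,5-dihydro-1,2-oxaborol-3-yl]-1-[(2S)-2-methyl-5-oxooxolan-2-yl]propyl acetate, via mixed boronic ester 27 (not isolated)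
Conditions: 12 (1.0 equiv), 26 (1.3 equiv), 4 Å molecular sieves, toluene, rt; then second-generation Grubbs catalyst RuCl2(H2IMes)(PCy3)(=CHPh) (10 mol %), toluene (0.005 M), 80 °C, argon sparge; pH 7 buffer
Reagents that add atoms: none
Why: Condensation with loss of water ties the C10 oxygen to boron; the ruthenium benzylidene then exchanges onto the unhindered monosubstituted C11 vinyl group, and the new alkylidene adds across the boron-bearing 1,1-disubstituted alkene ([2+2] cycloaddition to a ruthenacyclobutane, then cycloreversion), expelling ethylene and forming C11=C12. The closest known reaction type is boron-tethered ring-closing metathesis of mixed alkenylboronic esters of allylic alcohols to cyclic boronic half-esters, here in its demanding variant with a 1-substituted vinylboron partner, hence the high dilution, 80 °C and ethylene removal. The single ring closed is the five-membered 2,5-dihydro-1,2-oxaborole (O, B, C12, C11, C10), formed by metathesis of the two terminal methylene groups, and a five-membered ring can only hold its endocyclic alkene cis. No stereocentre is created; C10, C15 and C16 are spectators. The step needs boron cis to C10 across C11=C12, which the ring enforces, and site selectivity, which is secured because the catalyst loads only at the C11 vinyl group while the trisubstituted C7=C8 alkene and the furan stay out; using 26 in excess and keeping C15 as its acetate leaves C10–OH as the only hydroxyl that can bind boron.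

Step 17
Reactants: 28 (1R)-3-[(5S)-5-[(2E)-5-(furan-3-yl)-2-methylpent-2-en-1-yl]-2-hydroxy-2,5-dihydro-1,2-oxaborol-3-yl]-1-[(2S)-2-methyl-5-oxooxolan-2-yl]propyl acetate
Product: 29 (1R,4E,6S,8E)-11-(furan-3-yl)-6-hydroxy-4,8-dimethyl-1-[(2S)-2-methyl-5-oxooxolan-2-yl]undeca-4,8-dien-1-yl acetate
Conditions: CH3I (5 equiv), Pd2(dba)3 (5 mol %), P(o-tol)3 (20 mol %), K2CO3, DMF–H2O, 50 °C; aq. NH4Cl
Reagents that add atoms: iodomethane, CI
Why: Suzuki–Miyaura coupling of the alkenylboron half-ester with iodomethane should replace boron by methyl with retention, so the methyl ends up cis to C10 (E alkene) and the C10 hydroxyl is set free; a lactone opened by carbonate recloses on the mildly acidic work-up and any lost acetate is restored in step 18.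

Step 18
Reactants: 29 (1R,4E,6S,8E)-11-(furan-3-yl)-6-hydroxy-4,8-dimethyl-1-[(2S)-2-methyl-5-oxooxolan-2-yl]undeca-4,8-dien-1-yl acetate
Product: 30 Irciformonin F
Conditions: Ac2O, pyridine, DMAP (cat.), CH2Cl2, 0 °C to rt
Reagents that add atoms: acetic anhydride, CC(=O)OC(C)=O
Why: DMAP-catalysed acetylation of the secondary allylic alcohol should complete the diacetate without touching any stereocentre or alkene.

**Compound list**

1 | (S)-epichlorohydrin, (2S)-2-(chloromethyl)oxirane | ClC[C@@H]1CO1 | starting material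
2 | ethynyltrimethylsilane | C#C[Si](C)(C)C | starting material
3 | (2S)-1-chloro-5-(trimethylsilyl)pent-4-yn-2-ol | ClC[C@@H](O)CC#C[Si](C)(C)C | intermediate
4 | trimethyl{3-[(2S)-oxiran-2-yl]prop-1-yn-1-yl}silane | C1[C@@H](O1)CC#C[Si](C)(C)C | intermediate (not isolated)
5 | (3S)-6-(trimethylsilyl)hex-1-en-5-yn-3-ol | C=C[C@@H](O)CC#C[Si](C)(C)C | intermediate
6 | (3S)-hex-1-en-5-yn-3-ol | C=C[C@@H](O)CC#C | intermediate
7 | dimethylaluminium alkoxide of (3S,5E)-6-(dimethylalumanyl)-5-methylhexa-1,5-dien-3-ol | C=C[C@@H](O[Al](C)C)C/C(C)=C/[Al](C)C | intermediate (not isolated)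
8 | (3S,5E)-6-iodo-5-methylhexa-1,5-dien-3-ol | C=C[C@@H](O)C/C(C)=C/I | intermediate
9 | furan-3-carbaldehyde | O=Cc1ccoc1 | starting material
10 | 3-ethenylfuran | C=Cc1ccoc1 | intermediate
11 | 9-[2-(furan-3-yl)ethyl]-9-borabicyclo[3.3.1]nonane | C(Cc1ccoc1)B1C2CCCC1CCC2 | intermediate (not isolated)
12 | (3S,5E)-8-(furan-3-yl)-5-methylocta-1,5-dien-3-ol | C=C[C@@H](O)C/C(C)=C/CCc1ccoc1 | intermediate
13 | tert-butyl acetate | CC(=O)OC(C)(C)C | starting material
14 | 2,3-dibromoprop-1-ene | C=C(Br)CBr | starting material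
15 | tert-butyl 4-bromopent-4-enoate | C=C(Br)CCC(=O)OC(C)(C)C | intermediate
16 | 4-bromopent-4-enal | C=C(Br)CCC=O | intermediate
17 | isopropenylmagnesium bromide | CC(=C)[Mg]Br | starting material
18 | 6-bromo-2-methylhepta-1,6-dien-3-ol (racemic) | C=C(C)C(O)CCC(Br)=C | intermediate
19 | triethyl orthoacetate | CCOC(C)(OCC)OCC | starting material
20 | 6-bromo-3-[(1-ethoxyethenyl)oxy]-2-methylhepta-1,6-diene | C=C(OCC)OC(CCC(Br)=C)C(C)=C | intermediate (not isolated)
21 | ethyl (4E)-8-bromo-4-methylnona-4,8-dienoate | CCOC(=O)CC/C(C)=C/CCC(Br)=C | intermediate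
22 | ethyl 3-[(2R,3R)-3-(3-bromobut-3-en-1-yl)-2-methyloxiran-2-yl]propanoate | CCOC(=O)CC[C@@]1(C)O[C@@H]1CCC(Br)=C | intermediate
23 | (5S)-5-[(1R)-4-bromo-1-hydroxypent-4-en-1-yl]-5-methyloxolan-2-one | C=C(Br)CC[C@@H](O)[C@]1(C)CCC(=O)O1 | intermediate
24 | (1R)-4-bromo-1-[(2S)-2-methyl-5-oxooxolan-2-yl]pent-4-en-1-yl acetate | C=C(Br)CC[C@@H](OC(C)=O)[C@]1(C)CCC(=O)O1 | intermediate
25 | (1R)-1-[(2S)-2-methyl-5-oxooxolan-2-yl]-4-(4,4,5,5-tetramethyl-1,3,2-dioxaborolan-2-yl)pent-4-en-1-yl acetate | C=C(B1OC(C)(C)C(C)(C)O1)CC[C@@H](OC(C)=O)[C@]2(C)CCC(=O)O2 | intermediate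
26 | [(5R)-5-acetoxy-5-[(2S)-2-methyl-5-oxooxolan-2-yl]pent-1-en-2-yl]boronic acid | C=C(B(O)O)CC[C@@H](OC(C)=O)[C@]1(C)CCC(=O)O1 | intermediate
27 | (3S,5E)-8-(furan-3-yl)-5-methylocta-1,5-dien-3-yl hydrogen [(5R)-5-acetoxy-5-[(2S)-2-methyl-5-oxooxolan-2-yl]pent-1-en-2-yl]boronate | C=C[C@@H](OB(O)C(=C)CC[C@@H](OC(C)=O)[C@]1(C)CCC(=O)O1)C/C(C)=C/CCc1ccoc1 | intermediate (not isolated)
28 | (1R)-3-[(5S)-5-[(2E)-5-(furan-3-yl)-2-methylpent-2-en-1-yl]-2-hydroxy-2,5-dihydro-1,2-oxaborol-3-yl]-1-[(2S)-2-methyl-5-oxooxolan-2-yl]propyl acetate | OB1O[C@@H](C/C(C)=C/CCc2ccoc2)C=C1CC[C@@H](OC(C)=O)[C@]3(C)CCC(=O)O3 | intermediate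
29 | (1R,4E,6S,8E)-11-(furan-3-yl)-6-hydroxy-4,8-dimethyl-1-[(2S)-2-methyl-5-oxooxolan-2-yl]undeca-4,8-dien-1-yl acetate | O[C@H](/C=C(\C)CC[C@@H](OC(C)=O)[C@]1(C)CCC(=O)O1)C/C(C)=C/CCc1ccoc1 | intermediate
30 | Irciformonin F, (1R,4E,6S,8E)-11-(furan-3-yl)-4,8-dimethyl-1-[(2S)-2-methyl-5-oxooxolan-2-yl]undeca-4,8-diene-1,6-diyl diacetate | CC(=O)O[C@H](/C=C(\C)CC[C@@H](OC(C)=O)[C@]1(C)CCC(=O)O1)C/C(C)=C/CCc1ccoc1 | target

**Step count**

Total: 18 steps. Longest linear sequence: 12 steps (steps 7 to 18); the alcohol half joins after 5 linear steps (1 to 4 and 6), with step 5 as a one-step side branch.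

**Steps most likely to fail**

Step 16. Ring closure onto the hindered boron-bearing 1,1-disubstituted alkene may be too slow, so that dimerisation through the C11 vinyl group, catalyst decay or protodeboronation take over. The fallback gives up the template and sets out from 12 and 24. Alcohol 12 is acetylated (Ac2O, pyridine, DMAP) to (3S,5E)-8-(furan-3-yl)-5-methylocta-1,5-dien-3-yl acetate F1. Bromide 24 is methylated by Negishi coupling (MeZnCl, Pd(PPh3)4, THF) to (1R)-4-methyl-1-[(2S)-2-methyl-5-oxooxolan-2-yl]pent-4-en-1-yl acetate F2. Untethered cross-metathesis of F1 with excess F2 (second-generation Hoveyda–Grubbs catalyst RuCl2(H2IMes)(=CH-C6H4-2-O-i-Pr), CH2Cl2, 40 °C) should then give 30 together with its C11=C12 Z isomer, to be separated on AgNO3-impregnated silica or by HPLC. This returns to the route at 30, at the price of geometric control.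

Step 17. Transmetalation of the cyclic half-ester may lag behind protodeboronation, quaternisation of the phosphine by CH3I, or base-induced ester cleavage. The fallback reverses the polarity and sets out from 28. Ipso-iododeboronation with N-iodosuccinimide (1.0 equiv, MeCN, 0 °C, dark) should proceed with retention and give (1R,4Z,6S,8E)-11-(furan-3-yl)-6-hydroxy-4-iodo-8-methyl-1-[(2S)-2-methyl-5-oxooxolan-2-yl]undeca-4,8-dien-1-yl acetate F3, with iodine cis to C10. Negishi coupling of F3 with MeZnCl (3 equiv, Pd(PPh3)4, THF, rt), again with retention, returns to the route at 29.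

Step 15. The hydrolysis equilibrium of the pinacol ester may not be pulled to completion, or the liberated 1-substituted vinylboronic acid may oligomerise or lose boron during isolation. The fallback sets out from 25. KHF2 in aqueous MeOH should convert it into potassium [(5R)-5-acetoxy-5-[(2S)-2-methyl-5-oxooxolan-2-yl]pent-1-en-2-yl]trifluoroborate F4, a salt that can be purified by precipitation and stored. Silica-gel-promoted hydrolysis (SiO2, H2O, EtOAc, rt) just before the union returns to the route at 26.

Further compounds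
F1 | step 16 | (3S,5E)-8-(furan-3-yl)-5-methylocta-1,5-dien-3-yl acetate | C=C[C@@H](OC(C)=O)C/C(C)=C/CCc1ccoc1
F2 | step 16 | (1R)-4-methyl-1-[(2S)-2-methyl-5-oxooxolan-2-yl]pent-4-en-1-yl acetate | C=C(C)CC[C@@H](OC(C)=O)[C@]1(C)CCC(=O)O1
F3 | step 17 | (1R,4Z,6S,8E)-11-(furan-3-yl)-6-hydroxy-4-iodo-8-methyl-1-[(2S)-2-methyl-5-oxooxolan-2-yl]undeca-4,8-dien-1-yl acetate | O[C@H](/C=C(\I)CC[C@@H](OC(C)=O)[C@]1(C)CCC(=O)O1)C/C(C)=C/CCc1ccoc1
F4 | step 15 | potassium [(5R)-5-acetoxy-5-[(2S)-2-methyl-5-oxooxolan-2-yl]pent-1-en-2-yl]trifluoroborate | [K+].C=C([B-](F)(F)F)CC[C@@H](OC(C)=O)[C@]1(C)CCC(=O)O1
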